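The constants used here belong to no real substance; the run is a simulation.

If [partner] stays nearly constant through a run, I can freeze it and treat each flask as a simple chain, so I reckon that level first.

    substrate → intermediate (k1 = 0.0066 s⁻¹, Ea1 = 92.0 kJ mol⁻¹)
    gas ⇌ partner, rate k2*(csat - [partner]) (k2 = 0.049 s⁻¹, csat = 200 mM)
    partner + intermediate → target (k3 = 0.42 L mol⁻¹ s⁻¹, Ea3 = 42.0 kJ mol⁻¹)
    substrate + target → side product A (k4 = 0.0045 L mol⁻¹ s⁻¹, Ea4 = 61.0 kJ mol⁻¹)
    2 partner → homo product (k5 = 2.1 L mol⁻¹ s⁻¹, Ea5 = 68.0 kJ mol⁻¹)
    intermediate → side product B (k6 = 0.0073 s⁻¹, Ea6 = 89.0 kJ mol⁻¹)
    (constants at 70 °C)

common to all: substrate 0.80 M; gas 200 mM (held); time 3.0 min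
- dusk: temperature 30 °C
- summer: temperature 70 °C
- spring: at 70 °C until 40 s, from then on at 30 °C
- winter: temperature 50 °C

- percent here means substrate units held: one side product A counts as two
- where a step has two of a species, its rate is k times that concentration squared, and two are used at each turn
- at the start none of partner is dissolved
- at 70 °C the constants are as listed, elsewhere as the activation energies make them

- the flask with the highest amount of target, in percent of the substrate charged ("all alike" if they lie within 1.5 percentage points) (dusk / summer / spring / winter / all alike)
- final target, as a percentage of the substrate charged, in dusk
- final target, as a percentage of the substrate charged, in summer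
- final target, as a percentage of the substrate charged, in spring
- final target, as a percentage of the substrate charged, in winter

1. My bench rule says that gas feeds at full driving force and partner stands where this feed meets its loss to homo product. In summer that gives 0.0483 M, or 0.241 of saturation.

2. The rule's border is that same ratio reaching 1. In dusk the coupling constant is 0.0431 of its summer value, so the rule gives 0.233 M, more than the saturation 200 mM. No dissolved level can stand there, so the rule stops working.

3. I therefore keep the driving force. The inflow, transfer coefficient times (saturation − [partner]), equals the loss, with two partner leaving at each turn. I leave the use of partner by intermediate out of this balance. Its root is the frozen level: 0.0428 M in summer and 0.134 M in dusk. Even in dusk, the linearised time constant of [partner] about this level is 10.3 s, far shorter than the run of 3.0 min.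

4. With [partner] frozen, the step to target is pseudo-first-order in intermediate, so intermediate splits at a fixed share. Target gets 71.1% in summer and 98.5% in dusk, a higher share in the cold.

5. I rank the flasks by what the first step turns over in the time, and summer comes first. Share times turnover caps target at 49.4% in summer and 1.65% in dusk. My reckoning goes no further than these caps.

6. The forecast also names summer. It gives 0.75% for dusk, 33% for summer, 14.5% for spring and 8.2% for winter, and says “these are rough quasi-steady estimates, not an integration”.

7. The flasks end at 0.772% in dusk, 34.4% in summer, 15.1% in spring and 8.35% in winter, so summer holds the most target. Summer pays with 18.0% of side product B, against 0.731% in winter.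

8. At the end of summer, [partner] reads 0.0392 M, a little below the frozen level 0.0428 M, and the products read a share of 68.6%, counting each side product A as one target lost. For the neighbour flask, summer repeated at 45 °C, the same balance gives 0.0910 M and a share of 95.0%. That flask reads 0.0890 M of partner and a share of 94.9%. It ends with 4.96% target and 91% substrate.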